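**Remark on the chemistry (assumption):** the target has no stereocentre and no stereogenic double bond, so it is achiral and the request for a single enantiomer is met by the constitution alone. The C=N geometry of oxime-type intermediates is left undefined because both isomers converge in step 6.

## Structural features

The target is a 2-arylbenzofuran (O1, C2, C3, C3a, C4–C7, C7a) carrying a 3-hydroxy-4-methoxyphenyl ring (C1'–C6') at C2, a methoxy group at C3, a 3-methylbut-2-enyl (prenyl) chain at C5 and a free hydroxyl at C6. The prenyl olefin bears two methyl groups, so nothing in the molecule is stereogenic. The C2=C3 bond is a tetrasubstituted, aryl-conjugated enol ether inside the furan; together with the two phenols it makes the molecule electron-rich and sensitive to oxidants and strong acid. The prenyl group is ortho to the free C6 hydroxyl, so acid would close a 2,2-dimethylchroman and hydrogenation is excluded. Ring A is a resorcinol unit: O1 (on C7a) and the C6 oxygen are meta, C3a is para to the C6 oxygen and C5 is para to C7a. The real difficulty is the fully substituted furan with oxygen on C3 next to aryl on C2, built with the correct ortho carbon of the aryloxy unit as C3a, and the C5 (not C7) placement of the prenyl chain. The key step exploits three facts: the C2(aryl)–C3(OMe) unit has the oxidation level of an α-methoxy aryl ketone, O1–C7a is an aryl–oxygen bond, and C3a is an unsubstituted ortho carbon para to the C6 oxygen. An O-aryl oxime ether of that ketone can therefore deliver C3–C3a and O1–C2 in one sigmatropic/condensation event.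

## Logic of the disconnections

**15 to 14.** The two O–Si bonds (on the C6 and C3' oxygens) are cut. This leaves deprotection as the last step and keeps both phenols masked through all metal-mediated and acylating steps. The forward step must be neither acidic (chroman formation) nor reductive (prenyl olefin), which a buffered fluoride source satisfies.

**14 to 12 + 13.** The C5–CH2 bond of the prenyl chain is cut. The site is defined by a bromine atom carried from the start, so the C5/C7 ambiguity of phenol prenylation never arises and the acid-sensitive olefin enters after the key step. The forward step must transfer the allyl unit through its unsubstituted (α) terminus at a hindered, electron-rich C–Br bond.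

**12 to 9 (key disconnection, through 10 and 11).** The furan bonds C3–C3a and O1–C2 are cut together, with formal return of the nitrogen lost as an amide. In one sentence: the furan ring is closed by an acyl-triggered [3,3]-sigmatropic rearrangement and cyclo-condensation of the O-aryl oxime ether 9 of an α-methoxy aryl ketone. This removes the whole heterocycle and the C3 oxygenation problem at once and reduces the core to two simple arenes joined through N–O. The forward step must make the enamine tautomer on the OCH2 side only, attack the ortho carbon para to the silyloxy group, and avoid N–O heterolysis.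

**9 to 6 + 8.** The aryl C–O bond (future C7a–O1) is cut. This splits the molecule into a B-ring oxime and an A-ring dihalide of similar size. The forward step must arylate the oxime oxygen at the C–I bond and leave the C–Br bond untouched.

**6 to 5, and 5 to 2 + 3 (through 4).** The C=N bond is cut back to the ketone, then the aryl–carbonyl bond is cut to an aryl anion and a methoxyacetyl cation equivalent. This places the C3 methoxy group in a commercial two-carbon unit. The forward step must stop at the ketone stage.

**2 to 1 and 8 to 7.** The O–Si bonds are cut to two commercial halophenols whose substitution patterns already encode the 3'-hydroxy-4'-methoxy B ring and the O1/C5/C6 pattern of ring A.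

## Other disconnections considered

**Alternative 1:** (the route most chemists would draw first) cut C2–C3 and the C3 O–CH3 bond. Forward: base-mediated intramolecular Claisen (Dieckmann-type) closure of the aryl benzyl ether ester A1 to the 2-arylbenzofuran-3(2H)-one A2, then O-methylation of its enolate to reach 12. The chosen plan is preferred for three reasons. A2 is an ambident, doubly activated enol/ketone pair in which C-methylation competes with O-methylation. Its C2–H position on an electron-rich ring is prone to autoxidation. A1 needs a resorcylate with three differentiated oxygens, which costs extra protecting-group steps in the longest sequence.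

**Alternative 2:** cut the C2–C1' biaryl bond. Forward: Pd-catalysed C2–H arylation (or C2 metalation and cross-coupling) of the 3-methoxybenzofuran A3 with 2. This removes only the B ring; A3 still contains the difficult 3-alkoxyfuran and would itself have to come from a benzofuranone. In addition, the C5–Br bond of A3 competes with the aryl bromide partner for Pd, so the prenyl chain would have to enter earlier and survive more steps.

**Alternative 3:** cut only O1–C2. Forward: oxidative cyclisation (I2, an iodine(III) reagent or Pd(II)) of the α-methoxy-2-hydroxystilbene A4, modelled on the phenol-onto-stilbene cyclisations thought to lead to natural arylbenzofurans. A4 already holds the full carbon skeleton, so the key step forms one bond and simplifies little. A4 needs its own enol-ether synthesis, where C- and O-alkylation of a deoxybenzoin compete. The oxidant would also have to distinguish the enol ether from two electron-rich arenes, with over-oxidation at C3 the expected side path.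

Key step: step 6

## Route

Step 1
Reactants: 1 5-bromo-2-methoxyphenol
Product: 2 (5-bromo-2-methoxyphenoxy)triisopropylsilane
Conditions: TIPSCl, imidazole, DMF, rt
Reagents that add atoms: chlorotriisopropylsilane, CC(C)[Si](Cl)(C(C)C)C(C)C
Why: Imidazole-promoted silylation of a phenol; the bulky triisopropylsilyl ether should tolerate aryllithium, carbonate, mild acid and Pd coupling and is removable at the end without acid or hydrogen.

Step 2
Reactants: 2 (5-bromo-2-methoxyphenoxy)triisopropylsilane; 3 N,2-dimethoxy-N-methylacetamide
Product: 5 2-methoxy-1-{4-methoxy-3-[(triisopropylsilyl)oxy]phenyl}ethan-1-one, via aryllithium 4 (not isolated)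
Conditions: n-BuLi, THF, −78 °C; then 3, −78 → 0 °C; aq NH4Cl
Reagents that add atoms: none
Why: Bromine–lithium exchange is fast at −78 °C and the meta relation of C–Li and O–Si excludes anionic silyl migration; acylation by the N-methoxy-N-methylamide (Weinreb ketone synthesis) should deliver the ketone without over-addition.

Step 3
Reactants: 5 2-methoxy-1-{4-methoxy-3-[(triisopropylsilyl)oxy]phenyl}ethan-1-one
Product: 6 2-methoxy-1-{4-methoxy-3-[(triisopropylsilyl)oxy]phenyl}ethan-1-one oxime (E/Z mixture)
Conditions: NH2OH·HCl, NaOAc, EtOH, 60 °C
Reagents that add atoms: hydroxylamine hydrochloride, Cl.NO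
Why: Buffered oxime condensation that leaves the aryl silyl ether intact; the E/Z ratio is irrelevant because the C=N geometry is lost in step 6.

Step 4
Reactants: 7 2-bromo-5-iodophenol
Product: 8 (2-bromo-5-iodophenoxy)triisopropylsilane
Conditions: TIPSCl, imidazole, DMF, rt
Reagents that add atoms: chlorotriisopropylsilane, CC(C)[Si](Cl)(C(C)C)C(C)C
Why: Phenol silylation as in step 1; it masks the future C6 hydroxyl so that only the oxime oxygen is arylated in step 5, and its bulk later helps direct the rearrangement.

Step 5
Reactants: 6 2-methoxy-1-{4-methoxy-3-[(triisopropylsilyl)oxy]phenyl}ethan-1-one oxime; 8 (2-bromo-5-iodophenoxy)triisopropylsilane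
Product: 9 2-methoxy-1-{4-methoxy-3-[(triisopropylsilyl)oxy]phenyl}ethan-1-one O-{4-bromo-3-[(triisopropylsilyl)oxy]phenyl}oxime
Conditions: CuI (10 mol %), 1,10-phenanthroline (20 mol %), Cs2CO3, toluene, 70 °C
Reagents that add atoms: none
Why: Ullmann-type Cu(I)-catalysed O-arylation of a ketoxime; the C–I bond reacts far faster than the C–Br bond with copper, so the bromine reserved for the prenyl chain is kept, and ketoximes are expected to arylate on oxygen under these conditions.

Step 6
Reactants: 9 2-methoxy-1-{4-methoxy-3-[(triisopropylsilyl)oxy]phenyl}ethan-1-one O-{4-bromo-3-[(triisopropylsilyl)oxy]phenyl}oxime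
Product: 12 5-bromo-3-methoxy-2-{4-methoxy-3-[(triisopropylsilyl)oxy]phenyl}-6-[(triisopropylsilyl)oxy]-1-benzofuran, via N-trifluoroacetyl ene-hydroxylamine 10 (not isolated), via trifluoroacetamido dihydrobenzofuran aminal 11 (not isolated)
Conditions: TFAA (3 equiv), DMAP (10 mol %), CH2Cl2, 0 °C → rt
Reagents that add atoms: none
Why: N-Trifluoroacetylation of the oxime nitrogen and loss of one of the only available α-protons (the OCH2 group; the other flank is the aryl ring) gives the N-aryloxy enamide 10, whose O–N–C=C array corresponds to the ene-hydrazine of a Fischer indole synthesis. A concerted chair-like [3,3]-sigmatropic shift then breaks the weak N–O bond and forms C3–C3a at an ortho carbon of the aryloxy ring; the N-acyl group and the methoxy group on the migrating terminus both lower the barrier, so the shift should occur at or below room temperature. Tautomerisation restores the arene as an ortho-hydroxyaryl N-acyl ketimine, and the new phenol oxygen (O1) adds to the imine carbon in a 5-exo-trig closure to give the N,O-acetal 11. Ionisation of 11 at C2, assisted by O1 and the para-methoxyaryl ring, expels trifluoroacetamide and loss of H3 aromatises the furan, so the one ring formed is closed by the sequence [3,3] (C–C) then 5-exo-trig (C–O). The closest known reaction type is the acid- or acyl-promoted rearrangement of O-aryl ketoxime ethers to benzofurans, the oxygen counterpart of the Fischer indole synthesis. No stereocentre results, because the two sp3 centres of 11 are erased on aromatisation. The step needs site selectivity between the two ortho carbons of the aryloxy ring: the carbon para to the silyloxy group (future C3a) is electronically activated and flanked only by hydrogen, whereas the other lies between two oxygens and is shielded by the Si(i-Pr)3 group. It also needs chemoselectivity over Beckmann-type fragmentation of the α-alkoxy oxime, which activation at nitrogen (not at oxygen) and the poor leaving-group ability of aryloxide outside the concerted shift should secure.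

Step 7
Reactants: 12 5-bromo-3-methoxy-2-{4-methoxy-3-[(triisopropylsilyl)oxy]phenyl}-6-[(triisopropylsilyl)oxy]-1-benzofuran; 13 4,4,5,5-tetramethyl-2-(3-methylbut-2-en-1-yl)-1,3,2-dioxaborolane
Product: 14 3-methoxy-2-{4-methoxy-3-[(triisopropylsilyl)oxy]phenyl}-5-(3-methylbut-2-en-1-yl)-6-[(triisopropylsilyl)oxy]-1-benzofuran
Conditions: Pd-PEPPSI-IPent (3 mol %), aq K3PO4, THF, 65 °C
Reagents that add atoms: none
Why: Suzuki–Miyaura allylation of an aryl bromide; a bulky NHC–Pd catalyst should steer the allyl–Pd–aryl intermediate to reductive elimination at the unsubstituted terminus and give the linear prenyl arene, at a position fixed by the bromine carried from 7.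

Step 8
Reactants: 14 3-methoxy-2-{4-methoxy-3-[(triisopropylsilyl)oxy]phenyl}-5-(3-methylbut-2-en-1-yl)-6-[(triisopropylsilyl)oxy]-1-benzofuran
Product: 15 2-(3-hydroxy-4-methoxyphenyl)-3-methoxy-5-(3-methylbut-2-en-1-yl)-1-benzofuran-6-ol
Conditions: TBAF (2.4 equiv), AcOH (2.4 equiv), THF, 0 °C → rt
Reagents that add atoms: none
Why: Fluoride-induced cleavage of both aryl silyl ethers; acetic acid buffering avoids a free phenoxide, and the conditions are neither acidic enough to cyclise the ortho-prenylphenol nor reductive.

## Compound list

1 | 5-bromo-2-methoxyphenol | COc1ccc(Br)cc1O | starting material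
2 | (5-bromo-2-methoxyphenoxy)triisopropylsilane | COc1ccc(Br)cc1O[Si](C(C)C)(C(C)C)C(C)C | intermediate
3 | N,2-dimethoxy-N-methylacetamide | COCC(=O)N(C)OC | starting material
4 | {4-methoxy-3-[(triisopropylsilyl)oxy]phenyl}lithium (not isolated) | [Li]c1ccc(OC)c(O[Si](C(C)C)(C(C)C)C(C)C)c1 | intermediate
5 | 2-methoxy-1-{4-methoxy-3-[(triisopropylsilyl)oxy]phenyl}ethan-1-one | COCC(=O)c1ccc(OC)c(O[Si](C(C)C)(C(C)C)C(C)C)c1 | intermediate
6 | 2-methoxy-1-{4-methoxy-3-[(triisopropylsilyl)oxy]phenyl}ethan-1-one oxime (E/Z mixture) | COCC(=NO)c1ccc(OC)c(O[Si](C(C)C)(C(C)C)C(C)C)c1 | intermediate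
7 | 2-bromo-5-iodophenol | Oc1cc(I)ccc1Br | starting material
8 | (2-bromo-5-iodophenoxy)triisopropylsilane | CC(C)[Si](Oc1cc(I)ccc1Br)(C(C)C)C(C)C | intermediate
9 | 2-methoxy-1-{4-methoxy-3-[(triisopropylsilyl)oxy]phenyl}ethan-1-one O-{4-bromo-3-[(triisopropylsilyl)oxy]phenyl}oxime (E/Z mixture) | COCC(=NOc1ccc(Br)c(O[Si](C(C)C)(C(C)C)C(C)C)c1)c1ccc(OC)c(O[Si](C(C)C)(C(C)C)C(C)C)c1 | intermediate
10 | N-{4-bromo-3-[(triisopropylsilyl)oxy]phenoxy}-2,2,2-trifluoro-N-(2-methoxy-1-{4-methoxy-3-[(triisopropylsilyl)oxy]phenyl}ethenyl)acetamide (not isolated, olefin geometry undefined) | COC=C(N(Oc1ccc(Br)c(O[Si](C(C)C)(C(C)C)C(C)C)c1)C(=O)C(F)(F)F)c1ccc(OC)c(O[Si](C(C)C)(C(C)C)C(C)C)c1 | intermediate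
11 | N-(5-bromo-3-methoxy-2-{4-methoxy-3-[(triisopropylsilyl)oxy]phenyl}-6-[(triisopropylsilyl)oxy]-2,3-dihydro-1-benzofuran-2-yl)-2,2,2-trifluoroacetamide (not isolated, racemic diastereomer mixture) | COC1c2cc(Br)c(O[Si](C(C)C)(C(C)C)C(C)C)cc2OC1(NC(=O)C(F)(F)F)c1ccc(OC)c(O[Si](C(C)C)(C(C)C)C(C)C)c1 | intermediate
12 | 5-bromo-3-methoxy-2-{4-methoxy-3-[(triisopropylsilyl)oxy]phenyl}-6-[(triisopropylsilyl)oxy]-1-benzofuran | COc1ccc(-c2oc3cc(O[Si](C(C)C)(C(C)C)C(C)C)c(Br)cc3c2OC)cc1O[Si](C(C)C)(C(C)C)C(C)C | intermediate
13 | 4,4,5,5-tetramethyl-2-(3-methylbut-2-en-1-yl)-1,3,2-dioxaborolane | CC(C)=CCB1OC(C)(C)C(C)(C)O1 | starting material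
14 | 3-methoxy-2-{4-methoxy-3-[(triisopropylsilyl)oxy]phenyl}-5-(3-methylbut-2-en-1-yl)-6-[(triisopropylsilyl)oxy]-1-benzofuran | COc1ccc(-c2oc3cc(O[Si](C(C)C)(C(C)C)C(C)C)c(CC=C(C)C)cc3c2OC)cc1O[Si](C(C)C)(C(C)C)C(C)C | intermediate
15 | 2-(3-hydroxy-4-methoxyphenyl)-3-methoxy-5-(3-methylbut-2-en-1-yl)-1-benzofuran-6-ol | COc1ccc(-c2oc3cc(O)c(CC=C(C)C)cc3c2OC)cc1O | target

## Step count and risk

Total step count: 8. Longest linear sequence: 7 steps (1 → 2 → 5 → 6 → 9 → 12 → 14 → 15); the A-ring branch (7 → 8) adds one step before convergence at step 5.

**Step 6 (key step).** The most likely failures are: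
- attack at the wrong ortho carbon (the one between the two oxygens), if the electronic activation of that position outweighs the steric shielding;
- heterolysis of the N–O bond or Beckmann-type fragmentation of the activated α-alkoxy oxime before the sigmatropic shift;
- stalling at the N,O-acetal stage.

Fallback, setting out from 8 and 5 and returning at 12: the C3–C3a bond is made by Pd-enolate arylation instead of a sigmatropic shift. Compound 8 undergoes selective iodine–magnesium exchange (i-PrMgCl·LiCl, THF, −40 °C) and borylation (B(OMe)3, then aqueous acid) to give [4-bromo-3-(triisopropylsilyloxy)phenyl]boronic acid F1. Oxidation (H2O2, aq NaHCO3, THF) gives 4-bromo-3-(triisopropylsilyloxy)phenol F2. Iodination (NIS, MeCN, 0 °C) ortho to the hydroxyl and para to the silyloxy group gives 4-bromo-2-iodo-5-(triisopropylsilyloxy)phenol F3. Pd-catalysed α-arylation of ketone 5 with F3 at its C–I bond (Pd2(dba)3, Xantphos, K3PO4, toluene, 80 °C) gives 2-[5-bromo-2-hydroxy-4-(triisopropylsilyloxy)phenyl]-2-methoxy-1-[4-methoxy-3-(triisopropylsilyloxy)phenyl]ethan-1-one F4. Acid-catalysed cyclodehydration (TsOH, toluene, 60 °C) then closes O1–C2 and returns to 12.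

**Step 5.** The likely failures are competing N-arylation of the oxime (nitrone formation), carbonate-induced loss of a silyl group at 70 °C followed by phenoxide arylation, or erosion of the iodine/bromine selectivity.

Fallback, setting out from 8 and 5 and returning at 9: the N–O–aryl unit is brought in from a hydroxylamine surrogate and the C=N bond is formed afterwards. Pd-catalysed C–O coupling of 8 at its C–I bond with ethyl N-hydroxyacetimidate ([(allyl)PdCl]2, t-BuBrettPhos, Cs2CO3, toluene, 65 °C) gives ethyl N-[4-bromo-3-(triisopropylsilyloxy)phenoxy]ethanimidate F5. Mild hydrolysis (aq HCl, dioxane, 0 °C, then neutralisation) gives O-[4-bromo-3-(triisopropylsilyloxy)phenyl]hydroxylamine F6. Condensation with ketone 5 (pyridine, EtOH, rt) gives 9.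

**Step 7.** The likely failures are allyl transposition during transmetalation and reductive elimination, giving the 1,1-dimethylallyl isomer, and slow oxidative addition at the hindered, electron-rich C–Br bond next to the silyloxy group, allowing protodeboronation to win.

Fallback, setting out from 12 and returning at 14: a symmetric allyl group is coupled first, so that no regiochemical choice exists. Stille coupling with allyltributylstannane (Pd(PPh3)4, LiCl, DMF, 80 °C) gives 3-methoxy-2-[4-methoxy-3-(triisopropylsilyloxy)phenyl]-5-(prop-2-en-1-yl)-6-(triisopropylsilyloxy)-1-benzofuran F7. Olefin cross-metathesis with excess 2-methylbut-2-ene (second-generation Ru benzylidene catalyst, CH2Cl2, 40 °C) then converts allyl into prenyl and gives 14.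

**Step 8.** The likely failures are incomplete cleavage of the hindered C6 silyl ether flanked by the prenyl chain, and oxidative degradation of the very electron-rich product if phenoxide forms under fluoride.

Fallback, setting out from 12 and returning at 15: the order of deprotection and C–C coupling is reversed. Desilylation of the robust bromide 12 (TBAF, AcOH, THF) gives 5-bromo-2-(3-hydroxy-4-methoxyphenyl)-3-methoxy-1-benzofuran-6-ol F8. Suzuki–Miyaura prenylation of F8 with 13 (same catalyst, aq K3PO4, THF, 65 °C, degassed) then gives 15 directly, so the prenylated diphenol is never exposed to fluoride.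

## Further compounds

F1 | step 6 | [4-bromo-3-(triisopropylsilyloxy)phenyl]boronic acid | OB(O)c1ccc(Br)c(O[Si](C(C)C)(C(C)C)C(C)C)c1
F2 | step 6 | 4-bromo-3-(triisopropylsilyloxy)phenol | Oc1ccc(Br)c(O[Si](C(C)C)(C(C)C)C(C)C)c1
F3 | step 6 | 4-bromo-2-iodo-5-(triisopropylsilyloxy)phenol | Oc1cc(O[Si](C(C)C)(C(C)C)C(C)C)c(Br)cc1I
F4 | step 6 | 2-[5-bromo-2-hydroxy-4-(triisopropylsilyloxy)phenyl]-2-methoxy-1-[4-methoxy-3-(triisopropylsilyloxy)phenyl]ethan-1-one (racemic) | COC(C(=O)c1ccc(OC)c(O[Si](C(C)C)(C(C)C)C(C)C)c1)c1cc(Br)c(O[Si](C(C)C)(C(C)C)C(C)C)cc1O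
F5 | step 5 | ethyl N-[4-bromo-3-(triisopropylsilyloxy)phenoxy]ethanimidate | CCOC(C)=NOc1ccc(Br)c(O[Si](C(C)C)(C(C)C)C(C)C)c1
F6 | step 5 | O-[4-bromo-3-(triisopropylsilyloxy)phenyl]hydroxylamine | NOc1ccc(Br)c(O[Si](C(C)C)(C(C)C)C(C)C)c1
F7 | step 7 | 3-methoxy-2-[4-methoxy-3-(triisopropylsilyloxy)phenyl]-5-(prop-2-en-1-yl)-6-(triisopropylsilyloxy)-1-benzofuran | COc1ccc(-c2oc3cc(O[Si](C(C)C)(C(C)C)C(C)C)c(CC=C)cc3c2OC)cc1O[Si](C(C)C)(C(C)C)C(C)C
F8 | step 8 | 5-bromo-2-(3-hydroxy-4-methoxyphenyl)-3-methoxy-1-benzofuran-6-ol | COc1ccc(-c2oc3cc(O)c(Br)cc3c2OC)cc1O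
A1 | alternative 1 | methyl 5-bromo-2-{[4-methoxy-3-(triisopropylsilyloxy)phenyl]methoxy}-4-(triisopropylsilyloxy)benzoate | COC(=O)c1cc(Br)c(O[Si](C(C)C)(C(C)C)C(C)C)cc1OCc1ccc(OC)c(O[Si](C(C)C)(C(C)C)C(C)C)c1
A2 | alternative 1 | 5-bromo-2-[4-methoxy-3-(triisopropylsilyloxy)phenyl]-6-(triisopropylsilyloxy)-1-benzofuran-3(2H)-one (racemic) | COc1ccc(C2Oc3cc(O[Si](C(C)C)(C(C)C)C(C)C)c(Br)cc3C2=O)cc1O[Si](C(C)C)(C(C)C)C(C)C
A3 | alternative 2 | 5-bromo-3-methoxy-6-(triisopropylsilyloxy)-1-benzofuran | COc1coc2cc(O[Si](C(C)C)(C(C)C)C(C)C)c(Br)cc12
A4 | alternative 3 | 4-bromo-2-{(Z)-1-methoxy-2-[4-methoxy-3-(triisopropylsilyloxy)phenyl]ethenyl}-5-(triisopropylsilyloxy)phenol | CO/C(=C\c1ccc(OC)c(O[Si](C(C)C)(C(C)C)C(C)C)c1)c1cc(Br)c(O[Si](C(C)C)(C(C)C)C(C)C)cc1O
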